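(The data were generated by integration with constants of no real substance; the scatter is artificial.)

Amounts first: this flask holds 0.85 M of substrate and 0.850 M of partner, and its near twin, the ash run, held the same substrate with 1.2 M of partner.

| setting | ash | elm | larch | flask |
|---|---|---|---|---|
| substrate | 0.85 M | 0.85 M | 1.7 M | 0.85 M |
| partner | 1.2 M | 1.9 M | 0.85 M | 0.850 M |
| remark | run made earlier | run made earlier | run made earlier |  |
| time |  |  |  | 1.0 h |

- ash (time / min: double product / %, side product / %, substrate / %): 10.0: 26.1, 31.4, 13.3; 20.0: 28.1, 35.3, 9.6; 30.0: 26.3, 37.1, 7.5; 40.0: 26.9, 37.5, 11.7; 50.0: 25.7, 39.7, 9.2; 60.0: 26.6, 38.6, 8.4; 80.0: 26.5, 39.6, 8.9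
- elm (time / min: double product / %, side product / %, substrate / %): 4.00: 28.9, 6.3, 6.6; 12.0: 27.7, 9.4, 5.8; 20.0: 26.5, 9.8, 6.1; 30.0: 25.7, 10.2, 1.9; 40.0: 26.6, 11.5, 2.1; 60.0: 25.1, 13.0, 2.2; 80.0: 27.1, 13.6, 3.1
- larch (time / min: double product / %, side product / %, substrate / %): 6.00: 9.2, 43.9, 41.9; 10.0: 7.8, 43.3, 41.4; 20.0: 9.0, 44.9, 41.6; 40.0: 6.8, 45.7, 42.6; 80.0: 9.6, 43.7, 42.2

(readings scatter by 1 percentage point)

- a species is counted by the substrate in it: one side product counts as two
- the reaction counts as stopped when no species that holds the substrate changes by six tenths of a point or more over the second half of the time

* which holds at 1.0 h: what has brought the reaction to rest, or that it has not come to rest (all of the substrate has reacted / forward and back rates have come level / the partner has run out first / it is still moving)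
* how much double product there is at 1.0 h, in percent of the substrate charged
* how much side product there is at 1.0 h, in percent of the substrate charged

The ash readings show 86.7% of the substrate gone by 10.0 min, a time short against 1.0 h, and later read near 9.14% of it remaining. What stopped it? The larch run suggests an answer. Count two partners in each double product, one in each side product, and two for each substrate missing from the readings. The larch readings then count 0.497 partner used per substrate charged, against a charge of 0.500. So partner looks used up in the larch run, at that count of 0.497. Taking the ash run to have ended the same way, each run can be read by its partner cost n, the partner charged per substrate reacted, c(partner)/[c(substrate)·reacted share].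

The ash run reads 1.55. The larch run reads 0.861, a lower cost than the ash run, at a lower ratio of partner to substrate. A straight line between them puts this flask at n = 1.24. The reckoning here is therefore that this flask stops when its 0.850 M of partner has been spent at that cost, leaving 19.4% of the substrate, more than the ash reading. The cost does not tell how the reacted substrate divides between the products.

The forecast, which parts from this reckoning on the stop, gives forward and back rates have come level, 15% double product and 45% side product, and argues: “This points to equilibrium.”

The flask gives the partner has run out first, with 20.1% double product and 47.1% side product.

    double product ⇌ isomer of the product (K = 0.370, k = 0.00170 /s)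
    partner + single product → double product (k = 2.10 /M/s)
    substrate + partner → single product (k = 1.00 /M/s)
    substrate + single product → side product (k = 0.0180 /M/s)
    partner + double product → tris adduct (k = 0.670 /M/s)

At 1.00 h partner, the limiting reagent, stands at 0% of its charge and substrate at 18%. The flask's cost is thus 1.22, against the 1.24 reckoned.

The neighbour with 1.4 M of partner lies between the ash and elm runs, and the elm run, by its substrate readings from 30.0 min on, reads 2.29. A straight line between the ash and elm costs gives that neighbour a cost of 1.76, so 6.61% of its substrate should remain; the computed neighbour holds 5.58%.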